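The central phenol ring (C1 OH, C2 and C4 the 4-hydroxybenzyl groups, C3 the CH2CH2 bridge to ring A, C5/C6 unsubstituted) is cut at C4–C5 and C2–C3. The contiguous oxygen/benzyl/bridge/benzyl pattern on C1–C4 is that of a Robinson annulation product, so one operation joins a 2-benzylated β-keto allyl ester (C3, C4, bridge, ring A) to an arylethyl vinyl ketone (C1, C2, C5, C6) by Michael addition and amine-catalysed aldol condensation, closing the carbocycle with every skeletal carbon in place. The C4 ester that steers the annulation later leaves as CO2 and aromatises the ring. All phenols travel as benzyl ethers.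

Key step: step 8

Remarks on the chemistry:
- The target has no stereocentre, so the compound "as given" is the one achiral structure. The quaternary centre C4 of compounds 14–20 is racemic and vanishes on aromatisation.
- The central-ring numbering C1 (OH) to C6 is used throughout.
- Ionised or catalyst-bound forms of a numbered compound (enolates, enamines, salts) carry no number of their own.
- LDA is used as the commercial solution.

Step 1
Reactants: 1 3-hydroxy-5-methoxybenzaldehyde
Product: 2 3-(benzyloxy)-5-methoxybenzaldehyde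
Conditions: BnBr (1.1 equiv), K2CO3, DMF, rt
Reagents that add atoms: benzyl bromide, BrCc1ccccc1
Why: Williamson ether synthesis on the phenoxide; the non-enolisable aldehyde is inert to carbonate.

Step 2
Reactants: 2 3-(benzyloxy)-5-methoxybenzaldehyde
Product: 3 [3-(benzyloxy)-5-methoxyphenyl]methanol
Conditions: NaBH4, MeOH, 0 °C
Reagents that add atoms: none
Why: Borohydride reduction of an aryl aldehyde; the aryl ethers are untouched.

Step 3
Reactants: 3 [3-(benzyloxy)-5-methoxyphenyl]methanol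
Product: 4 1-(benzyloxy)-3-(bromomethyl)-5-methoxybenzene
Conditions: PBr3 (0.4 equiv), CH2Cl2, 0 °C to rt
Reagents that add atoms: phosphorus tribromide, BrP(Br)Br
Why: SN2 displacement of the activated phosphite ester by bromide, the standard conversion of 3,5-dialkoxybenzyl alcohols into their bromides.

Step 4
Reactants: 5 allyl acetoacetate (1.5 equiv); 6 4-(benzyloxy)benzyl chloride
Product: 7 allyl 2-[4-(benzyloxy)benzyl]-3-oxobutanoate (racemic, epimerisable)
Conditions: K2CO3, KI (cat.), acetone, reflux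
Reagents that add atoms: none
Why: C-alkylation of a β-keto ester enolate with a benzylic halide (iodide catalysis); the excess of the cheap acetoacetate should suppress dialkylation.

Step 5
Reactants: 7 allyl 2-[4-(benzyloxy)benzyl]-3-oxobutanoate; 4 1-(benzyloxy)-3-(bromomethyl)-5-methoxybenzene
Product: 8 allyl 2-[4-(benzyloxy)benzyl]-5-[3-(benzyloxy)-5-methoxyphenyl]-3-oxopentanoate (racemic, epimerisable)
Conditions: LDA (2.2 equiv), THF, −78 to 0 °C; then 4, −78 to 0 °C; cold 1 M HCl quench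
Reagents that add atoms: none
Why: Huckin–Weiler dianion alkylation: the second deprotonation occurs at the acetyl CH3 and this more basic γ-carbon alone is alkylated by the benzylic bromide, which builds the bridge without any alkene reduction in the presence of benzyl ethers.

Step 6
Reactants: 9 3-[4-(benzyloxy)phenyl]propanoic acid
Product: 11 3-[4-(benzyloxy)phenyl]-N-methoxy-N-methylpropanamide, via 3-[4-(benzyloxy)phenyl]-1-(1H-imidazol-1-yl)propan-1-one 10 (not isolated)
Conditions: CDI (1.1 equiv), CH2Cl2, rt; then MeNH(OMe)·HCl (1.2 equiv), rt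
Reagents that add atoms: N,O-dimethylhydroxylamine hydrochloride, CNOC.Cl; 1,1'-carbonyldiimidazole, O=C(n1ccnc1)n1ccnc1 (imidazolyl group in 10 only)
Why: Acyl imidazolide formation and aminolysis (Weinreb amide synthesis); the imidazole set free serves as the base for the amine hydrochloride.

Step 7
Reactants: 11 3-[4-(benzyloxy)phenyl]-N-methoxy-N-methylpropanamide
Product: 13 5-[4-(benzyloxy)phenyl]pent-1-en-3-one, via bromomagnesium alkoxide of 5-[4-(benzyloxy)phenyl]-3-[methoxy(methyl)amino]pent-1-en-3-ol (chelated tetrahedral adduct) 12 (not isolated)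
Conditions: CH2=CHMgBr (1.5 equiv), THF, 0 °C; inverse quench into cold 1 M HCl; used promptly (BHT, cold)
Reagents that add atoms: vinylmagnesium bromide, C=C[Mg]Br
Why: Weinreb ketone synthesis, in which the five-membered magnesium chelate prevents over-addition; the inverse acidic quench protonates the liberated N,O-dimethylhydroxylamine before it can add to the vinyl ketone.

Step 8
Reactants: 8 allyl 2-[4-(benzyloxy)benzyl]-5-[3-(benzyloxy)-5-methoxyphenyl]-3-oxopentanoate; 13 5-[4-(benzyloxy)phenyl]pent-1-en-3-one (1.2 equiv)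
Product: 16 allyl 1,3-bis[4-(benzyloxy)benzyl]-2-{2-[3-(benzyloxy)-5-methoxyphenyl]ethyl}-4-oxocyclohex-2-ene-1-carboxylate (racemic), via allyl 2-[4-(benzyloxy)benzyl]-2-{3-[3-(benzyloxy)-5-methoxyphenyl]propanoyl}-7-[4-(benzyloxy)phenyl]-5-oxoheptanoate 14 (not isolated), via allyl 1,3-bis[4-(benzyloxy)benzyl]-2-{2-[3-(benzyloxy)-5-methoxyphenyl]ethyl}-2-hydroxy-4-oxocyclohexane-1-carboxylate 15 (not isolated)
Conditions: DBU (5 mol %), MeCN, 0 °C; AcOH quench; then pyrrolidine (1.0 equiv), AcOH (1.0 equiv), toluene, 4 Å MS, 80 °C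
Reagents that add atoms: none
Why: DBU deprotonates 8 only at the carbon flanked by both carbonyls (C4), and this enolate adds to the terminal CH2 of 13 to form the C4–C5 bond and 1,5-diketone 14 (Michael addition). After the base is neutralised, pyrrolidine forms an enamine only at the unhindered C1 ketone; its C1=C2 enamine attacks the C3 ketone in a 6-(enolendo)-exo-trig aldol closure to 15, and loss of water through the iminium ion gives the tetrasubstituted C2=C3 enone 16. The closest known reaction type is the Robinson annulation of 2-alkyl β-keto esters with alkyl vinyl ketones, run as a base-catalysed Michael addition followed by a pyrrolidinium acetate aldol condensation. The one new stereocentre, quaternary C4, forms without control as a racemate, which is harmless because decarboxylative aromatisation removes it. Two selectivities are needed: alkylation at C4 and not at the bridge CH2, secured by the double activation of C4, and aldol in the direction C2 to C3 and not bridge-CH2 to C1, secured because the C3 ketone next to the quaternary carbon does not form an enamine, while the alternative C6 enamine could only close a four-membered ring and reverts.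

Step 9
Reactants: 16 allyl 1,3-bis[4-(benzyloxy)benzyl]-2-{2-[3-(benzyloxy)-5-methoxyphenyl]ethyl}-4-oxocyclohex-2-ene-1-carboxylate
Product: 19 allyl 1,3-bis[4-(benzyloxy)benzyl]-2-{2-[3-(benzyloxy)-5-methoxyphenyl]ethyl}-4-oxocyclohexa-2,5-diene-1-carboxylate (racemic), via allyl 1,3-bis[4-(benzyloxy)benzyl]-2-{2-[3-(benzyloxy)-5-methoxyphenyl]ethyl}-4-oxo-5-(phenylselanyl)cyclohex-2-ene-1-carboxylate 17 (not isolated), via allyl 1,3-bis[4-(benzyloxy)benzyl]-2-{2-[3-(benzyloxy)-5-methoxyphenyl]ethyl}-4-oxo-5-(phenylseleninyl)cyclohex-2-ene-1-carboxylate 18 (not isolated)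
Conditions: LDA (1.1 equiv), THF, −78 °C; PhSeBr, −78 °C; then AcOH, 30% H2O2, 0 °C to rt
Reagents that add atoms: phenylselanyl bromide, Br[Se]c1ccccc1 (in 17 and 18 only); hydrogen peroxide, OO (oxygen in 18 only)
Why: Kinetic deprotonation of the enone at the α′-CH2 (C6) gives the cross-conjugated enolate, which is selenenylated; after oxidation, syn-selenoxide elimination can only run towards C5 (Reich dehydrogenation), giving the 4,4-disubstituted cyclohexa-2,5-dienone.

Step 10
Reactants: 19 allyl 1,3-bis[4-(benzyloxy)benzyl]-2-{2-[3-(benzyloxy)-5-methoxyphenyl]ethyl}-4-oxocyclohexa-2,5-diene-1-carboxylate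
Product: 21 2,4-bis[4-(benzyloxy)benzyl]-3-{2-[3-(benzyloxy)-5-methoxyphenyl]ethyl}phenol, via 1,3-bis[4-(benzyloxy)benzyl]-2-{2-[3-(benzyloxy)-5-methoxyphenyl]ethyl}-4-oxocyclohexa-2,5-diene-1-carboxylic acid 20 (not isolated)
Conditions: Pd(PPh3)4 (5 mol %), morpholine (5 equiv), THF, rt
Reagents that add atoms: none
Why: Pd(0) ionises the allyl ester and morpholine traps the π-allyl fragment irreversibly (Tsuji–Trost deallylation); the liberated 4-carboxycyclohexa-2,5-dienone is a vinylogous β-keto acid that loses CO2 with aromatisation to the phenol, which erases the stereocentre.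

Step 11
Reactants: 21 2,4-bis[4-(benzyloxy)benzyl]-3-{2-[3-(benzyloxy)-5-methoxyphenyl]ethyl}phenol
Product: 22 2,4-bis(4-hydroxybenzyl)-3-[2-(3-hydroxy-5-methoxyphenyl)ethyl]phenol (target)
Conditions: H2 (1 atm), 10% Pd/C, EtOAc–MeOH, rt
Reagents that add atoms: none
Why: Catalytic hydrogenolysis of the three aryl benzyl ethers; the diarylmethane and bibenzyl C–C bonds and the aryl methyl ether are stable under these conditions.

Compound list
1 | 3-hydroxy-5-methoxybenzaldehyde | COc1cc(O)cc(C=O)c1 | starting material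
2 | 3-(benzyloxy)-5-methoxybenzaldehyde | COc1cc(OCc2ccccc2)cc(C=O)c1 | intermediate
3 | [3-(benzyloxy)-5-methoxyphenyl]methanol | COc1cc(OCc2ccccc2)cc(CO)c1 | intermediate
4 | 1-(benzyloxy)-3-(bromomethyl)-5-methoxybenzene | COc1cc(OCc2ccccc2)cc(CBr)c1 | intermediate
5 | allyl acetoacetate (prop-2-en-1-yl 3-oxobutanoate) | CC(=O)CC(=O)OCC=C | starting material
6 | 4-(benzyloxy)benzyl chloride | ClCc1ccc(OCc2ccccc2)cc1 | starting material
7 | allyl 2-[4-(benzyloxy)benzyl]-3-oxobutanoate (racemic, epimerisable) | CC(=O)C(Cc1ccc(OCc2ccccc2)cc1)C(=O)OCC=C | intermediate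
8 | allyl 2-[4-(benzyloxy)benzyl]-5-[3-(benzyloxy)-5-methoxyphenyl]-3-oxopentanoate (racemic, epimerisable) | C=CCOC(=O)C(Cc1ccc(OCc2ccccc2)cc1)C(=O)CCc1cc(OC)cc(OCc2ccccc2)c1 | intermediate
9 | 3-[4-(benzyloxy)phenyl]propanoic acid | OC(=O)CCc1ccc(OCc2ccccc2)cc1 | starting material
10 | 3-[4-(benzyloxy)phenyl]-1-(1H-imidazol-1-yl)propan-1-one | O=C(CCc1ccc(OCc2ccccc2)cc1)n1ccnc1 | intermediate
11 | 3-[4-(benzyloxy)phenyl]-N-methoxy-N-methylpropanamide | CON(C)C(=O)CCc1ccc(OCc2ccccc2)cc1 | intermediate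
12 | bromomagnesium alkoxide of 5-[4-(benzyloxy)phenyl]-3-[methoxy(methyl)amino]pent-1-en-3-ol (chelated tetrahedral adduct) | C=CC(O[Mg]Br)(CCc1ccc(OCc2ccccc2)cc1)N(C)OC | intermediate
13 | 5-[4-(benzyloxy)phenyl]pent-1-en-3-one | C=CC(=O)CCc1ccc(OCc2ccccc2)cc1 | intermediate
14 | allyl 2-[4-(benzyloxy)benzyl]-2-{3-[3-(benzyloxy)-5-methoxyphenyl]propanoyl}-7-[4-(benzyloxy)phenyl]-5-oxoheptanoate (racemic) | C=CCOC(=O)C(Cc1ccc(OCc2ccccc2)cc1)(CCC(=O)CCc1ccc(OCc2ccccc2)cc1)C(=O)CCc1cc(OC)cc(OCc2ccccc2)c1 | intermediate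
15 | allyl 1,3-bis[4-(benzyloxy)benzyl]-2-{2-[3-(benzyloxy)-5-methoxyphenyl]ethyl}-2-hydroxy-4-oxocyclohexane-1-carboxylate (racemic, mixture of diastereomers) | C=CCOC(=O)C1(Cc2ccc(OCc3ccccc3)cc2)CCC(=O)C(Cc2ccc(OCc3ccccc3)cc2)C1(O)CCc1cc(OC)cc(OCc2ccccc2)c1 | intermediate
16 | allyl 1,3-bis[4-(benzyloxy)benzyl]-2-{2-[3-(benzyloxy)-5-methoxyphenyl]ethyl}-4-oxocyclohex-2-ene-1-carboxylate (racemic) | C=CCOC(=O)C1(Cc2ccc(OCc3ccccc3)cc2)CCC(=O)C(Cc2ccc(OCc3ccccc3)cc2)=C1CCc1cc(OC)cc(OCc2ccccc2)c1 | intermediate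
17 | allyl 1,3-bis[4-(benzyloxy)benzyl]-2-{2-[3-(benzyloxy)-5-methoxyphenyl]ethyl}-4-oxo-5-(phenylselanyl)cyclohex-2-ene-1-carboxylate (racemic, mixture of diastereomers) | C=CCOC(=O)C1(Cc2ccc(OCc3ccccc3)cc2)CC([Se]c2ccccc2)C(=O)C(Cc2ccc(OCc3ccccc3)cc2)=C1CCc1cc(OC)cc(OCc2ccccc2)c1 | intermediate
18 | allyl 1,3-bis[4-(benzyloxy)benzyl]-2-{2-[3-(benzyloxy)-5-methoxyphenyl]ethyl}-4-oxo-5-(phenylseleninyl)cyclohex-2-ene-1-carboxylate (racemic, mixture of diastereomers) | C=CCOC(=O)C1(Cc2ccc(OCc3ccccc3)cc2)CC([Se](=O)c2ccccc2)C(=O)C(Cc2ccc(OCc3ccccc3)cc2)=C1CCc1cc(OC)cc(OCc2ccccc2)c1 | intermediate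
19 | allyl 1,3-bis[4-(benzyloxy)benzyl]-2-{2-[3-(benzyloxy)-5-methoxyphenyl]ethyl}-4-oxocyclohexa-2,5-diene-1-carboxylate (racemic) | C=CCOC(=O)C1(Cc2ccc(OCc3ccccc3)cc2)C=CC(=O)C(Cc2ccc(OCc3ccccc3)cc2)=C1CCc1cc(OC)cc(OCc2ccccc2)c1 | intermediate
20 | 1,3-bis[4-(benzyloxy)benzyl]-2-{2-[3-(benzyloxy)-5-methoxyphenyl]ethyl}-4-oxocyclohexa-2,5-diene-1-carboxylic acid (racemic) | OC(=O)C1(Cc2ccc(OCc3ccccc3)cc2)C=CC(=O)C(Cc2ccc(OCc3ccccc3)cc2)=C1CCc1cc(OC)cc(OCc2ccccc2)c1 | intermediate
21 | 2,4-bis[4-(benzyloxy)benzyl]-3-{2-[3-(benzyloxy)-5-methoxyphenyl]ethyl}phenol | COc1cc(OCc2ccccc2)cc(CCc2c(Cc3ccc(OCc4ccccc4)cc3)ccc(O)c2Cc2ccc(OCc3ccccc3)cc2)c1 | intermediate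
22 | 2,4-bis(4-hydroxybenzyl)-3-[2-(3-hydroxy-5-methoxyphenyl)ethyl]phenol (achiral) | COc1cc(O)cc(CCc2c(Cc3ccc(O)cc3)ccc(O)c2Cc2ccc(O)cc2)c1 | target

Total step count: 11
Longest linear sequence: 8 steps (steps 1, 2, 3, 5, 8, 9, 10, 11)

Steps most likely to fail

1. Step 8. The ring closure may run in the wrong direction (enolisation of the bridge CH2 beside the hindered ketone and attack on the C1 carbonyl), may stall at the hindered C3 carbonyl, or the non-enolisable β-keto ester may suffer amine-induced retro-Claisen cleavage. The fallback sets out from 8 and generates the C2 nucleophile regiospecifically by conjugate reduction. Purchased (E)-3-[4-(benzyloxy)phenyl]prop-2-enoic acid (OC(=O)/C=C/c1ccc(OCc2ccccc2)cc1) would be converted with CDI and MeNH(OMe)·HCl into (E)-3-[4-(benzyloxy)phenyl]-N-methoxy-N-methylprop-2-enamide F1. Vinylmagnesium bromide with inverse acidic quench should then give the cross-conjugated dienone (E)-1-[4-(benzyloxy)phenyl]penta-1,4-dien-3-one F2. DBU-catalysed Michael addition of 8 to the unsubstituted vinyl terminus of F2 should give allyl (E)-2-[4-(benzyloxy)benzyl]-2-{3-[3-(benzyloxy)-5-methoxyphenyl]propanoyl}-7-[4-(benzyloxy)phenyl]-5-oxohept-6-enoate F3. Conjugate reduction of the styryl enone of F3 with Stryker's reagent ([(Ph3P)CuH]6, toluene, rt) forms the copper enolate at C2 only, and this closes onto the C3 ketone (reductive aldol cyclisation). The fallback comes back to the route at aldol 15, which is dehydrated (MsCl, Et3N, then DBU) to 16.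

2. Step 9. Deprotonation may occur at the γ-position (bridge CH2) to give the extended dienolate, the selenium electrophile or the peroxide may attack the allyl alkene, or the dienone may be over-oxidised. The fallback sets out from 16 and reverses the order of decarboxylation and dehydrogenation. Pd(PPh3)4/morpholine (THF, 50 °C) should cleave the allyl ester to 1,3-bis[4-(benzyloxy)benzyl]-2-{2-[3-(benzyloxy)-5-methoxyphenyl]ethyl}-4-oxocyclohex-2-ene-1-carboxylic acid F4. This vinylogous β-keto acid should lose CO2 on warming to give 2,4-bis[4-(benzyloxy)benzyl]-3-{2-[3-(benzyloxy)-5-methoxyphenyl]ethyl}cyclohex-2-en-1-one F5. Aerobic palladium-catalysed dehydrogenation of the cyclohexenone to the phenol (Pd(TFA)2, 2-(dimethylamino)pyridine, TsOH, O2, DMSO, 80 °C) then comes back to the route at 21.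

3. Step 5. γ-Metalation of the α-substituted β-keto ester may be incomplete, or proton transfer, O-alkylation or attack of the base on the allyl ester may erode the alkylation. The fallback sets out from 4 and builds the β-keto ester through a dioxinone instead of a dianion. The lithium dienolate of commercial 2,2,6-trimethyl-4H-1,3-dioxin-4-one (LDA, THF, −78 °C) would be alkylated at the 6-methyl group with bromide 4 to give 6-{2-[3-(benzyloxy)-5-methoxyphenyl]ethyl}-2,2-dimethyl-4H-1,3-dioxin-4-one F6. Heating F6 with allyl alcohol in toluene (110 °C, loss of acetone, acylketene trapping) should give allyl 5-[3-(benzyloxy)-5-methoxyphenyl]-3-oxopentanoate F7. C-Benzylation of F7 with 6 (K2CO3, KI, acetone) comes back to the route at 8.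

Further compounds
F1 | step 8 | (E)-3-[4-(benzyloxy)phenyl]-N-methoxy-N-methylprop-2-enamide | CON(C)C(=O)/C=C/c1ccc(OCc2ccccc2)cc1
F2 | step 8 | (E)-1-[4-(benzyloxy)phenyl]penta-1,4-dien-3-one | C=CC(=O)/C=C/c1ccc(OCc2ccccc2)cc1
F3 | step 8 | allyl (E)-2-[4-(benzyloxy)benzyl]-2-{3-[3-(benzyloxy)-5-methoxyphenyl]propanoyl}-7-[4-(benzyloxy)phenyl]-5-oxohept-6-enoate (racemic) | C=CCOC(=O)C(Cc1ccc(OCc2ccccc2)cc1)(CCC(=O)/C=C/c1ccc(OCc2ccccc2)cc1)C(=O)CCc1cc(OC)cc(OCc2ccccc2)c1
F4 | step 9 | 1,3-bis[4-(benzyloxy)benzyl]-2-{2-[3-(benzyloxy)-5-methoxyphenyl]ethyl}-4-oxocyclohex-2-ene-1-carboxylic acid (racemic) | OC(=O)C1(Cc2ccc(OCc3ccccc3)cc2)CCC(=O)C(Cc2ccc(OCc3ccccc3)cc2)=C1CCc1cc(OC)cc(OCc2ccccc2)c1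
F5 | step 9 | 2,4-bis[4-(benzyloxy)benzyl]-3-{2-[3-(benzyloxy)-5-methoxyphenyl]ethyl}cyclohex-2-en-1-one (racemic) | O=C1CCC(Cc2ccc(OCc3ccccc3)cc2)C(CCc2cc(OC)cc(OCc3ccccc3)c2)=C1Cc1ccc(OCc2ccccc2)cc1
F6 | step 5 | 6-{2-[3-(benzyloxy)-5-methoxyphenyl]ethyl}-2,2-dimethyl-4H-1,3-dioxin-4-one | CC1(C)OC(CCc2cc(OC)cc(OCc3ccccc3)c2)=CC(=O)O1
F7 | step 5 | allyl 5-[3-(benzyloxy)-5-methoxyphenyl]-3-oxopentanoate | C=CCOC(=O)CC(=O)CCc1cc(OC)cc(OCc2ccccc2)c1
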